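**Plan** (flavan numbering; the bottom unit is the one with C4H2, then middle, then top)
1. Retrosynthesis: the three gallate esters and the 21 benzyl ethers come off last; the bond C4(top)–C8(middle) is cut to a C4-alkoxy epicatechin electrophile; C4–H of the middle unit is traced back to a tertiary C4 alcohol; then O1–C8a and C4–C4a of the middle unit are cut together, followed by C4–C8(bottom) and C2–C3.
2. Forward: C8-lithiated, protected epicatechin is acylated by the Weinreb amide of a syn glycolate aldol; the resulting ketone and 3,5-bis(benzyloxy)benzyne fuse ring A onto the chain and close ring C of the middle unit; C4 is deoxygenated; the top unit is joined by Lewis acid condensation; threefold galloylation and hydrogenolysis finish.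
3. Enabling feature: in ring A of the middle unit, C8a and C4a are adjacent carbons that carry O1 and C4, and C4a lies next to the C5 oxygen, so an alkoxide (O1) and a ketone (C4) can be added across a 3-alkoxyaryne in exactly this orientation.
4. Stereochemistry: C2/C3 of the bottom and top units come from (−)-epicatechin; C2/C3 of the middle unit from an oxazolidinone-controlled Evans syn aldol; C4 of the middle unit from cis hydride delivery by a silane held on the C3 oxygen; C4 of the top unit from arene attack on the C4 cation anti to the C3 hydroxyl.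

Key step: step 11

Remark: compounds 5, 16 and 33 are taken as purchased, and the C4 carbinol of 24–27 is drawn as one epimer although either would serve, because step 14 planarises this centre.

**Step 1**
Reactants: 1 (−)-epicatechin
Product: 2 5,7,3',4'-tetra-O-benzyl-(−)-epicatechin
Conditions: BnBr (4.4 equiv), K2CO3, DMF, 0 °C → rt
Reagents that add atoms: benzyl bromide, BrCc1ccccc1
Why: Williamson etherification in which carbonate deprotonates only the four phenols, so the C3 alcohol stays free and the C2/C3 stereocentres are untouched.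

**Step 2**
Reactants: 2 5,7,3',4'-tetra-O-benzyl-(−)-epicatechin
Product: 3 8-bromo-5,7,3',4'-tetra-O-benzylepicatechin
Conditions: NBS (1.0 equiv), CH2Cl2, −78 °C → rt
Reagents that add atoms: N-bromosuccinimide, O=C1CCC(=O)N1Br
Why: Electrophilic aromatic bromination of the phloroglucinol-type ring A, which in benzylated flavan-3-ols is known to occur at C8 in preference to C6 with one equivalent of NBS at low temperature.

**Step 3**
Reactants: 3 8-bromo-5,7,3',4'-tetra-O-benzylepicatechin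
Product: 4 8-bromo-3-O-(tert-butyldimethylsilyl)-5,7,3',4'-tetra-O-benzylepicatechin
Conditions: TBSCl, imidazole, DMF, rt
Reagents that add atoms: tert-butyldimethylsilyl chloride, CC(C)(C)[Si](C)(C)Cl
Why: Standard silylation of the secondary alcohol, giving an ether that tolerates t-BuLi and is cleaved by fluoride far more slowly than a triethylsilyl ether.

**Step 4**
Reactants: 5 2-(allyloxy)acetic acid; 6 (S)-4-benzyl-1,3-oxazolidin-2-one
Product: 8 (S)-3-[2-(allyloxy)acetyl]-4-benzyl-1,3-oxazolidin-2-one, via mixed pivalic anhydride 7 (not isolated)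
Conditions: PivCl, Et3N, THF, −20 °C; then 6, LiCl, rt
Reagents that add atoms: none
Why: N-acylation of the oxazolidinone through a mixed anhydride activated by LiCl and Et3N, a routine entry to glycolyl imides.

**Step 5**
Reactants: 8 (S)-3-[2-(allyloxy)acetyl]-4-benzyl-1,3-oxazolidin-2-one; 9 3,4-bis(benzyloxy)benzaldehyde
Product: 11 (S)-3-[(2S,3R)-2-(allyloxy)-3-[3,4-bis(benzyloxy)phenyl]-3-hydroxypropanoyl]-4-benzyl-1,3-oxazolidin-2-one, via Z dibutylboron enolate 10 (not isolated)
Conditions: Bu2BOTf, i-Pr2NEt, CH2Cl2, −78 → 0 °C; then 9, −78 → 0 °C; pH 7 buffer, MeOH, H2O2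
Reagents that add atoms: none
Why: Evans syn aldol in which the Z boron enolate reacts through a Zimmerman–Traxler chair on the face remote from the benzyl group of the auxiliary, setting the future C3 (2S of the acyl chain) and C2 (3R) of the middle unit as a syn pair.

**Step 6**
Reactants: 11 syn aldol imide
Product: 12 (2S,3R)-2-(allyloxy)-3-[3,4-bis(benzyloxy)phenyl]-3-hydroxy-N-methoxy-N-methylpropanamide
Conditions: MeNHOMe·HCl, AlMe3, CH2Cl2, −20 → 0 °C
Reagents that add atoms: N,O-dimethylhydroxylamine hydrochloride, CNOC.Cl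
Why: Aluminium amide transamidation of an Evans aldol imide to the Weinreb amide, assisted by the free β-hydroxyl and returning the auxiliary.

**Step 7**
Reactants: 12 Weinreb amide
Product: 13 (2S,3R)-2-(allyloxy)-3-[3,4-bis(benzyloxy)phenyl]-N-methoxy-N-methyl-3-(triethylsilyloxy)propanamide
Conditions: TESCl, imidazole, DMF, 0 °C → rt
Reagents that add atoms: chlorotriethylsilane, CC[Si](Cl)(CC)CC
Why: Standard silylation of the benzylic hydroxyl, which removes the acidic proton for the organolithium step and later serves as the fluoride-labile source of the C2 alkoxide.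

**Step 8**
Reactants: 4 8-bromo-3-O-(tert-butyldimethylsilyl)-5,7,3',4'-tetra-O-benzylepicatechin; 13 silylated Weinreb amide
Product: 15 8-[(2S,3R)-2-(allyloxy)-3-[3,4-bis(benzyloxy)phenyl]-3-(triethylsilyloxy)propanoyl]-3-O-(tert-butyldimethylsilyl)-5,7,3',4'-tetra-O-benzylepicatechin, via C8 aryllithium 14 (not isolated)
Conditions: 4, t-BuLi (2.0 equiv), THF, −78 °C; then 13, −78 → −40 °C; H2O
Reagents that add atoms: none
Why: Bromine–lithium exchange followed by Weinreb ketone synthesis, in which the chelated tetrahedral adduct prevents over-addition and keeps the α-alkoxy centre intact until work-up.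

**Step 9**
Reactants: 16 3,5-bis(benzyloxy)phenol
Product: 17 2-bromo-3,5-bis(benzyloxy)phenol
Conditions: NBS (1.0 equiv), CH2Cl2, −78 → 0 °C
Reagents that add atoms: N-bromosuccinimide, O=C1CCC(=O)N1Br
Why: Electrophilic bromination of a phenol in a non-polar solvent, directed ortho to the hydroxyl by hydrogen bonding to the reagent, the two ortho positions being equivalent.

**Step 10**
Reactants: 17 2-bromo-3,5-bis(benzyloxy)phenol
Product: 20 3,5-bis(benzyloxy)-2-(trimethylsilyl)phenyl trifluoromethanesulfonate, via aryl trimethylsilyl ether 18 (not isolated), via lithium silylphenoxide 19 (not isolated)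
Conditions: HMDS, THF, 65 °C, evaporate; n-BuLi, THF, −78 °C; then Tf2O, −78 °C → rt
Reagents that add atoms: hexamethyldisilazane, C[Si](C)(C)N[Si](C)(C)C; trifluoromethanesulfonic anhydride, O=S(=O)(OS(=O)(=O)C(F)(F)F)C(F)(F)F
Why: O-silylation, bromine–lithium exchange with 1,3 O→C silyl shift (retro-Brook rearrangement) and triflation of the phenoxide, the standard sequence from an ortho-bromophenol to an ortho-silylaryl triflate.

**Step 11**
Reactants: 15 C8 ketone with C2 triethylsilyl ether and C3 allyl ether; 20 3,5-bis(benzyloxy)-2-(trimethylsilyl)phenyl trifluoromethanesulfonate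
Product: 24 3-O-allyl-4-hydroxy-5,7,3',4'-tetra-O-benzylepicatechin-(4→8)-3-O-(tert-butyldimethylsilyl)-5,7,3',4'-tetra-O-benzylepicatechin (tertiary C4 alcohol), via 3,5-bis(benzyloxy)benzyne 21 (not isolated), via caesium C2 alkoxide 22 (not isolated), via C4a aryl caesium 23 (not isolated)
Conditions: CsF, 18-crown-6, THF, 0 °C → rt; 15 and 20 (2 equiv) added slowly; H2O work-up
Reagents that add atoms: none
Why: Proposed new method: fluoride strips the aryl trimethylsilyl group of 20 with loss of triflate to give aryne 21 and at the same time cleaves the triethylsilyl ether of 15 to the caesium C2 alkoxide 22, which adds to the aryne carbon remote from the flanking benzyloxy group (forming O1–C8a) to give aryl anion 23, and this anion adds to the C4 ketone (forming C4–C4a). The closest known reaction type is the aryne annulation of ortho-hydroxyaryl ketones and salicylates to xanthenols and xanthones, where a phenoxide adds and the aryl anion closes on the carbonyl; an aliphatic aldol alkoxide has not been used in this way. Ring C of the middle unit closes by 6-exo-trig attack of the C4a anion on the C4 carbonyl. The new C4 carbinol centre is under substrate control (equatorial C2 aryl, axial C3 allyloxy, the bulky bottom aryl pseudo-axial and anti to the C3 oxygen to avoid the C5 benzyloxy group), but either epimer serves because C4 is planarised in step 14. The step needs oxygen at C8a and carbon at C4a, which the benzyloxy group next to the aryne bond (the future C5 oxygen) secures by stabilising the anion at C4a inductively; it also needs ring closure to outrun retro-aldol cleavage and protonation, for which the slow fluoride release of the alkoxide into excess aryne, the aprotic medium and the non-migrating allyl ether at C3 are chosen.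

**Step 12**
Reactants: 24 tertiary C4 alcohol with C3 allyl ether
Product: 26 4-hydroxy-5,7,3',4'-tetra-O-benzylepicatechin-(4→8)-3-O-(tert-butyldimethylsilyl)-5,7,3',4'-tetra-O-benzylepicatechin (3,4-diol), via E-propenyl ether 25 (not isolated)
Conditions: [Ir(cod)(PMePh2)2]PF6 (cat., H2-activated), THF, rt; then OsO4 (cat.), NMO, acetone/H2O, rt
Reagents that add atoms: none
Why: Iridium-hydride-catalysed isomerisation of the allyl ether to the propenyl ether, then catalytic dihydroxylation of the enol ether and collapse of the hemiacetal, a neutral two-stage deallylation that spares benzyl ethers, the silyl ether and the acid-labile tertiary benzylic alcohol.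

**Step 13**
Reactants: 26 3,4-diol
Product: 27 3-O-(diisopropylsilyl)-4-hydroxy-5,7,3',4'-tetra-O-benzylepicatechin-(4→8)-3-O-(tert-butyldimethylsilyl)-5,7,3',4'-tetra-O-benzylepicatechin
Conditions: i-Pr2SiHCl, imidazole, CH2Cl2, 0 °C; used without delay
Reagents that add atoms: chlorodiisopropylsilane, CC(C)[SiH](Cl)C(C)C
Why: Silylation with a small chlorosilane that is selective for the secondary C3 hydroxyl over the hindered tertiary C4 hydroxyl and places a hydride donor on the face of ring C that carries the C3 oxygen.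

**Step 14**
Reactants: 27 C3 diisopropylsilyl ether of the tertiary C4 alcohol
Product: 30 octa-O-benzylprocyanidin B2 [5,7,3',4'-tetra-O-benzylepicatechin-(4β→8)-5,7,3',4'-tetra-O-benzylepicatechin], via C4 carbenium ion 28 (not isolated), via fluorosilyl ether 29 (not isolated)
Conditions: BF3·OEt2 (1.2 equiv), CH2Cl2 (0.005 M), −78 → −40 °C; aq NaHCO3; crude 29, TBAF, THF, rt
Reagents that add atoms: none
Why: Proposed new method: BF3 ionises the doubly benzylic tertiary C4 alcohol of 27 to carbenium ion 28, whose nearest hydride source is the Si–H held on the C3 oxygen, so hydride should pass to C4 through a five-membered cyclic transition state on the face that carries the C3 oxygen (C4–H cis to C3–O, bottom aryl trans, the 4β configuration), the silicon being capped by fluoride from the borate to give 29 before fluoride clears both silyl groups; the closest known reaction types are the silicon-tethered intramolecular ionic hydrogenation of alkenols and the Lewis-acid-promoted intramolecular hydrosilylation of β-silyloxy ketones, which run through six-membered transition states, whereas untethered hydride donors are known to attack such C4 cations from the opposite face.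

**Step 15**
Reactants: 2 5,7,3',4'-tetra-O-benzyl-(−)-epicatechin
Product: 31 5,7,3',4'-tetra-O-benzyl-4β-(2-ethoxyethoxy)epicatechin (C4 alkoxy trans to the C3 hydroxyl)
Conditions: DDQ, 2-ethoxyethanol, CH2Cl2, rt
Reagents that add atoms: 2-ethoxyethanol, CCOCCO
Why: DDQ-mediated benzylic oxidation at C4 of the electron-rich flavan with capture of the cation by the alcohol anti to the C3 hydroxyl, the standard preparation of flavan C4 electrophiles.

**Step 16**
Reactants: 30 octa-O-benzylprocyanidin B2; 31 C4 electrophile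
Product: 32 dodeca-O-benzylprocyanidin C1 [epicatechin-(4β→8)-epicatechin-(4β→8)-epicatechin with all twelve phenols benzylated and three free C3 hydroxyls]
Conditions: TMSOTf (cat.), CH2Cl2, −78 °C; 30 in excess (recovered)
Reagents that add atoms: none
Why: Lewis-acid-catalysed Friedel–Crafts-type condensation established for benzylated procyanidins, in which the C4 cation from 31 is attacked by C8 of the upper unit of the dimer (its only free C8) anti to the C3 hydroxyl, setting the top C4 as 4β.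

**Step 17**
Reactants: 32 dodeca-O-benzylprocyanidin C1; 33 3,4,5-tris(benzyloxy)benzoic acid (three molecules are taken up per molecule of 32)
Product: 34 dodeca-O-benzylprocyanidin C1 3,3',3''-tris[3,4,5-tris(benzyloxy)benzoate]
Conditions: 33 (6 equiv), DCC (6 equiv), DMAP, CH2Cl2, rt
Reagents that add atoms: 3,4,5-tris(benzyloxy)benzoic acid (33), OC(=O)c1cc(OCc9ccccc9)c(OCc9ccccc9)c(OCc9ccccc9)c1
Why: Threefold Steglich esterification in which each of the three secondary C3 hydroxyls is acylated by one molecule of DCC-activated 33 through the acylpyridinium formed with DMAP, a known way to install protected gallates on hindered flavan-3-ols; the acid is used in excess so that all three esters form.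

**Step 18**
Reactants: 34 perbenzylated trigallate
Product: 35 procyanidin C1 3,3',3''-tri-O-gallate
Conditions: H2 (1 atm), Pd(OH)2/C, THF/MeOH/H2O, rt
Reagents that add atoms: none
Why: Hydrogenolysis of the 21 benzyl ethers under neutral conditions that leave the gallate esters, the interflavan bonds and all stereocentres intact.

**Compound list**
1 | (−)-epicatechin, (2R,3R) | Oc1cc(O)c2c(c1)O[C@H](c1ccc(O)c(O)c1)[C@H](O)C2 | starting material
2 | 5,7,3',4'-tetra-O-benzyl-(−)-epicatechin | O[C@@H]1Cc2c(OCc9ccccc9)cc(OCc9ccccc9)cc2O[C@@H]1c1ccc(OCc9ccccc9)c(OCc9ccccc9)c1 | intermediate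
3 | 8-bromo-5,7,3',4'-tetra-O-benzylepicatechin | O[C@@H]1Cc2c(OCc9ccccc9)cc(OCc9ccccc9)c(Br)c2O[C@@H]1c1ccc(OCc9ccccc9)c(OCc9ccccc9)c1 | intermediate
4 | 8-bromo-3-O-(tert-butyldimethylsilyl)-5,7,3',4'-tetra-O-benzylepicatechin | CC(C)(C)[Si](C)(C)O[C@@H]1Cc2c(OCc9ccccc9)cc(OCc9ccccc9)c(Br)c2O[C@@H]1c1ccc(OCc9ccccc9)c(OCc9ccccc9)c1 | intermediate
5 | 2-(allyloxy)acetic acid | C=CCOCC(=O)O | starting material
6 | (S)-4-benzyl-1,3-oxazolidin-2-one | O=C1N[C@@H](Cc2ccccc2)CO1 | starting material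
7 | 2-(allyloxy)acetic pivalic anhydride (not isolated) | C=CCOCC(=O)OC(=O)C(C)(C)C | intermediate
8 | (S)-3-[2-(allyloxy)acetyl]-4-benzyl-1,3-oxazolidin-2-one | C=CCOCC(=O)N1[C@@H](Cc2ccccc2)COC1=O | intermediate
9 | 3,4-bis(benzyloxy)benzaldehyde | O=Cc1ccc(OCc2ccccc2)c(OCc2ccccc2)c1 | starting material
10 | Z dibutylboron enolate of 8 (not isolated) | C=CCO/C=C(\OB(CCCC)CCCC)N1[C@@H](Cc2ccccc2)COC1=O | intermediate
11 | (S)-3-[(2S,3R)-2-(allyloxy)-3-[3,4-bis(benzyloxy)phenyl]-3-hydroxypropanoyl]-4-benzyl-1,3-oxazolidin-2-one | C=CCO[C@@H]([C@H](O)c1ccc(OCc9ccccc9)c(OCc9ccccc9)c1)C(=O)N1[C@@H](Cc2ccccc2)COC1=O | intermediate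
12 | (2S,3R)-2-(allyloxy)-3-[3,4-bis(benzyloxy)phenyl]-3-hydroxy-N-methoxy-N-methylpropanamide | C=CCO[C@@H]([C@H](O)c1ccc(OCc9ccccc9)c(OCc9ccccc9)c1)C(=O)N(C)OC | intermediate
13 | (2S,3R)-2-(allyloxy)-3-[3,4-bis(benzyloxy)phenyl]-N-methoxy-N-methyl-3-(triethylsilyloxy)propanamide | C=CCO[C@@H]([C@H](O[Si](CC)(CC)CC)c1ccc(OCc9ccccc9)c(OCc9ccccc9)c1)C(=O)N(C)OC | intermediate
14 | 8-lithio-3-O-(tert-butyldimethylsilyl)-5,7,3',4'-tetra-O-benzylepicatechin (not isolated) | CC(C)(C)[Si](C)(C)O[C@@H]1Cc2c(OCc9ccccc9)cc(OCc9ccccc9)c([Li])c2O[C@@H]1c1ccc(OCc9ccccc9)c(OCc9ccccc9)c1 | intermediate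
15 | 8-[(2S,3R)-2-(allyloxy)-3-[3,4-bis(benzyloxy)phenyl]-3-(triethylsilyloxy)propanoyl]-3-O-(tert-butyldimethylsilyl)-5,7,3',4'-tetra-O-benzylepicatechin | C=CCO[C@@H]([C@H](O[Si](CC)(CC)CC)c1ccc(OCc9ccccc9)c(OCc9ccccc9)c1)C(=O)c1c(OCc9ccccc9)cc(OCc9ccccc9)c2c1O[C@H](c1ccc(OCc9ccccc9)c(OCc9ccccc9)c1)[C@H](O[Si](C)(C)C(C)(C)C)C2 | intermediate
16 | 3,5-bis(benzyloxy)phenol | Oc1cc(OCc9ccccc9)cc(OCc9ccccc9)c1 | starting material
17 | 2-bromo-3,5-bis(benzyloxy)phenol | Oc1cc(OCc9ccccc9)cc(OCc9ccccc9)c1Br | intermediate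
18 | [2-bromo-3,5-bis(benzyloxy)phenoxy]trimethylsilane (not isolated) | C[Si](C)(C)Oc1cc(OCc9ccccc9)cc(OCc9ccccc9)c1Br | intermediate
19 | lithium 3,5-bis(benzyloxy)-2-(trimethylsilyl)phenoxide (not isolated) | [Li]Oc1cc(OCc9ccccc9)cc(OCc9ccccc9)c1[Si](C)(C)C | intermediate
20 | 3,5-bis(benzyloxy)-2-(trimethylsilyl)phenyl trifluoromethanesulfonate | O=S(=O)(Oc1cc(OCc9ccccc9)cc(OCc9ccccc9)c1[Si](C)(C)C)C(F)(F)F | intermediate
21 | 3,5-bis(benzyloxy)benzyne (not isolated) | C1#CC(OCc9ccccc9)=CC(OCc9ccccc9)=C1 | intermediate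
22 | caesium C2 alkoxide of 15, triethylsilyl group removed (not isolated) | C=CCO[C@@H]([C@H]([O-])c1ccc(OCc9ccccc9)c(OCc9ccccc9)c1)C(=O)c1c(OCc9ccccc9)cc(OCc9ccccc9)c2c1O[C@H](c1ccc(OCc9ccccc9)c(OCc9ccccc9)c1)[C@H](O[Si](C)(C)C(C)(C)C)C2.[Cs+] | intermediate
23 | aryl caesium after O1–C8a bond formation, charge at C4a between the two oxygen-bearing carbons (not isolated) | C=CCO[C@@H]([C@H](Oc1cc(OCc9ccccc9)cc(OCc9ccccc9)[c-]1)c1ccc(OCc9ccccc9)c(OCc9ccccc9)c1)C(=O)c1c(OCc9ccccc9)cc(OCc9ccccc9)c2c1O[C@H](c1ccc(OCc9ccccc9)c(OCc9ccccc9)c1)[C@H](O[Si](C)(C)C(C)(C)C)C2.[Cs+] | intermediate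
24 | 3-O-allyl-4-hydroxy-5,7,3',4'-tetra-O-benzylepicatechin-(4→8)-3-O-(tert-butyldimethylsilyl)-5,7,3',4'-tetra-O-benzylepicatechin, C4 hydroxyl cis to the C3 oxygen | C=CCO[C@@H]1[C@@](O)(c2c(OCc9ccccc9)cc(OCc9ccccc9)c3c2O[C@H](c2ccc(OCc9ccccc9)c(OCc9ccccc9)c2)[C@H](O[Si](C)(C)C(C)(C)C)C3)c2c(OCc9ccccc9)cc(OCc9ccccc9)cc2O[C@@H]1c1ccc(OCc9ccccc9)c(OCc9ccccc9)c1 | intermediate
25 | 3-O-[(E)-prop-1-enyl] analogue of 24 (not isolated) | C/C=C/O[C@@H]1[C@@](O)(c2c(OCc9ccccc9)cc(OCc9ccccc9)c3c2O[C@H](c2ccc(OCc9ccccc9)c(OCc9ccccc9)c2)[C@H](O[Si](C)(C)C(C)(C)C)C3)c2c(OCc9ccccc9)cc(OCc9ccccc9)cc2O[C@@H]1c1ccc(OCc9ccccc9)c(OCc9ccccc9)c1 | intermediate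
26 | 4-hydroxy-5,7,3',4'-tetra-O-benzylepicatechin-(4→8)-3-O-(tert-butyldimethylsilyl)-5,7,3',4'-tetra-O-benzylepicatechin (cis-3,4-diol) | O[C@@H]1[C@@](O)(c2c(OCc9ccccc9)cc(OCc9ccccc9)c3c2O[C@H](c2ccc(OCc9ccccc9)c(OCc9ccccc9)c2)[C@H](O[Si](C)(C)C(C)(C)C)C3)c2c(OCc9ccccc9)cc(OCc9ccccc9)cc2O[C@@H]1c1ccc(OCc9ccccc9)c(OCc9ccccc9)c1 | intermediate
27 | 3-O-(diisopropylsilyl) ether of 26 | CC(C)[SiH](C(C)C)O[C@@H]1[C@@](O)(c2c(OCc9ccccc9)cc(OCc9ccccc9)c3c2O[C@H](c2ccc(OCc9ccccc9)c(OCc9ccccc9)c2)[C@H](O[Si](C)(C)C(C)(C)C)C3)c2c(OCc9ccccc9)cc(OCc9ccccc9)cc2O[C@@H]1c1ccc(OCc9ccccc9)c(OCc9ccccc9)c1 | intermediate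
28 | C4 carbenium ion of 27 as hydroxytrifluoroborate (not isolated) | CC(C)[SiH](C(C)C)O[C@@H]1[C+](c2c(OCc9ccccc9)cc(OCc9ccccc9)c3c2O[C@H](c2ccc(OCc9ccccc9)c(OCc9ccccc9)c2)[C@H](O[Si](C)(C)C(C)(C)C)C3)c2c(OCc9ccccc9)cc(OCc9ccccc9)cc2O[C@@H]1c1ccc(OCc9ccccc9)c(OCc9ccccc9)c1.O[B-](F)(F)F | intermediate
29 | 3-O-(fluorodiisopropylsilyl)-5,7,3',4'-tetra-O-benzylepicatechin-(4β→8)-3-O-(tert-butyldimethylsilyl)-5,7,3',4'-tetra-O-benzylepicatechin (not isolated) | CC(C)[Si](F)(C(C)C)O[C@@H]1[C@@H](c2c(OCc9ccccc9)cc(OCc9ccccc9)c3c2O[C@H](c2ccc(OCc9ccccc9)c(OCc9ccccc9)c2)[C@H](O[Si](C)(C)C(C)(C)C)C3)c2c(OCc9ccccc9)cc(OCc9ccccc9)cc2O[C@@H]1c1ccc(OCc9ccccc9)c(OCc9ccccc9)c1 | intermediate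
30 | octa-O-benzylprocyanidin B2, 5,7,3',4'-tetra-O-benzylepicatechin-(4β→8)-5,7,3',4'-tetra-O-benzylepicatechin | O[C@@H]1[C@@H](c2c(OCc9ccccc9)cc(OCc9ccccc9)c3c2O[C@H](c2ccc(OCc9ccccc9)c(OCc9ccccc9)c2)[C@H](O)C3)c2c(OCc9ccccc9)cc(OCc9ccccc9)cc2O[C@@H]1c1ccc(OCc9ccccc9)c(OCc9ccccc9)c1 | intermediate
31 | 5,7,3',4'-tetra-O-benzyl-4β-(2-ethoxyethoxy)epicatechin, C4 alkoxy trans to the C3 hydroxyl | CCOCCO[C@H]1c2c(OCc9ccccc9)cc(OCc9ccccc9)cc2O[C@H](c2ccc(OCc9ccccc9)c(OCc9ccccc9)c2)[C@@H]1O | intermediate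
32 | dodeca-O-benzylprocyanidin C1, three free C3 hydroxyls | O[C@@H]1[C@@H](c2c(OCc9ccccc9)cc(OCc9ccccc9)c3c2O[C@H](c2ccc(OCc9ccccc9)c(OCc9ccccc9)c2)[C@H](O)C3)c2c(OCc9ccccc9)cc(OCc9ccccc9)c([C@H]3c4c(OCc9ccccc9)cc(OCc9ccccc9)cc4O[C@H](c4ccc(OCc9ccccc9)c(OCc9ccccc9)c4)[C@@H]3O)c2O[C@@H]1c1ccc(OCc9ccccc9)c(OCc9ccccc9)c1 | intermediate
33 | 3,4,5-tris(benzyloxy)benzoic acid | OC(=O)c1cc(OCc9ccccc9)c(OCc9ccccc9)c(OCc9ccccc9)c1 | starting material
34 | dodeca-O-benzylprocyanidin C1 3,3',3''-tris[3,4,5-tris(benzyloxy)benzoate] | O=C(O[C@@H]1[C@@H](c2c(OCc9ccccc9)cc(OCc9ccccc9)c3c2O[C@H](c2ccc(OCc9ccccc9)c(OCc9ccccc9)c2)[C@H](OC(=O)c2cc(OCc9ccccc9)c(OCc9ccccc9)c(OCc9ccccc9)c2)C3)c2c(OCc9ccccc9)cc(OCc9ccccc9)c([C@H]3c4c(OCc9ccccc9)cc(OCc9ccccc9)cc4O[C@H](c4ccc(OCc9ccccc9)c(OCc9ccccc9)c4)[C@@H]3OC(=O)c3cc(OCc9ccccc9)c(OCc9ccccc9)c(OCc9ccccc9)c3)c2O[C@@H]1c1ccc(OCc9ccccc9)c(OCc9ccccc9)c1)c1cc(OCc9ccccc9)c(OCc9ccccc9)c(OCc9ccccc9)c1 | intermediate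
35 | procyanidin C1 3,3',3''-tri-O-gallate | O=C(O[C@@H]1[C@@H](c2c(O)cc(O)c3c2O[C@H](c2ccc(O)c(O)c2)[C@H](OC(=O)c2cc(O)c(O)c(O)c2)C3)c2c(O)cc(O)c([C@H]3c4c(O)cc(O)cc4O[C@H](c4ccc(O)c(O)c4)[C@@H]3OC(=O)c3cc(O)c(O)c(O)c3)c2O[C@@H]1c1ccc(O)c(O)c1)c1cc(O)c(O)c(O)c1 | target

**Totals and risks**
Total step count: 18. Longest linear sequence: 12 steps (steps 4–8, 11–14 and 16–18, from 5 and 6 to 35).

Step 11 (new method). The transient C2 alkoxide may undergo retro-aldol cleavage before it meets the aryne. The aryl anion may be protonated before it closes on the hindered ketone. The α-alkoxy centre may epimerise in the basic medium, and the bottom silyl ether may be lost to fluoride. The fallback uses known chemistry, sets out from 2 and 4 and rejoins the route at 24. The C3 hydroxyl of 2 is allylated (NaH, allyl bromide, DMF) to 3-O-allyl-5,7,3',4'-tetra-O-benzylepicatechin F1. DDQ in wet CH2Cl2 oxidises C4 to 3-O-allyl-4β-hydroxy-5,7,3',4'-tetra-O-benzylepicatechin F2. Dess–Martin periodinane gives the 2,3-cis 3-allyloxy-5,7-bis(benzyloxy)-2-[3,4-bis(benzyloxy)phenyl]chroman-4-one F3. Aryllithium 14 (from 4 and t-BuLi as in step 8) then adds to the C4 carbonyl anti to the C3 allyloxy group to give tertiary alcohol 24. Ring A of the middle unit is then inherited from epicatechin and only the C4–C8 bond is made.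

Step 14 (new method). Hydride transfer through the five-membered transition state may be too slow. Intermolecular hydride delivery to the opposite face (poor facial selectivity), loss of the C3 proton from the cation to an enol ether, or cleavage of the Si–O bond by the Lewis acid could then take over. The fallback uses known chemistry, sets out from 2 and 31 and rejoins the route at 30. Compound 31 is condensed with an excess of 2 (TMSOTf, CH2Cl2, −78 °C); C8 of 2 attacks the C4 cation anti to the C3 hydroxyl and gives octa-O-benzylprocyanidin B2 30 directly. The 4β configuration is then set by the arene instead of by hydride; no compound outside the list is formed (entry F0).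

Step 8. The hindered, basic aryllithium may deprotonate the Weinreb amide at the α-alkoxy carbon (loss of configuration, return of debrominated material) or add too slowly. The fallback sets out from 13 and rejoins the route at 15. Amide 13 is reduced with i-Bu2AlH (THF, −78 °C) to (2S,3R)-2-(allyloxy)-3-[3,4-bis(benzyloxy)phenyl]-3-(triethylsilyloxy)propanal F4, a smaller and more reactive electrophile. Aryllithium 14 is added at −78 °C to give the secondary C8 carbinol F5 (both carbinol epimers), and Dess–Martin oxidation gives ketone 15.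

**Further compounds**
F1 | step 11 | 3-O-allyl-5,7,3',4'-tetra-O-benzylepicatechin | C=CCO[C@@H]1Cc2c(OCc9ccccc9)cc(OCc9ccccc9)cc2O[C@@H]1c1ccc(OCc9ccccc9)c(OCc9ccccc9)c1
F2 | step 11 | 3-O-allyl-4β-hydroxy-5,7,3',4'-tetra-O-benzylepicatechin (C4 hydroxyl trans to the C3 oxygen) | C=CCO[C@@H]1[C@@H](O)c2c(OCc9ccccc9)cc(OCc9ccccc9)cc2O[C@@H]1c1ccc(OCc9ccccc9)c(OCc9ccccc9)c1
F3 | step 11 | 2,3-cis 3-(allyloxy)-5,7-bis(benzyloxy)-2-[3,4-bis(benzyloxy)phenyl]chroman-4-one | C=CCO[C@@H]1C(=O)c2c(OCc9ccccc9)cc(OCc9ccccc9)cc2O[C@@H]1c1ccc(OCc9ccccc9)c(OCc9ccccc9)c1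
F0 | step 14 | none | none
F4 | step 8 | (2S,3R)-2-(allyloxy)-3-[3,4-bis(benzyloxy)phenyl]-3-(triethylsilyloxy)propanal | C=CCO[C@@H]([C@H](O[Si](CC)(CC)CC)c1ccc(OCc9ccccc9)c(OCc9ccccc9)c1)C=O
F5 | step 8 | secondary carbinol from addition of 14 to F4 (both carbinol epimers) | C=CCO[C@@H]([C@H](O[Si](CC)(CC)CC)c1ccc(OCc9ccccc9)c(OCc9ccccc9)c1)C(O)c1c(OCc9ccccc9)cc(OCc9ccccc9)c2c1O[C@H](c1ccc(OCc9ccccc9)c(OCc9ccccc9)c1)[C@H](O[Si](C)(C)C(C)(C)C)C2
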